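**Plan**

- Retrosynthetic cuts, in order: the phenol O–CH3 bond (protecting group); both benzylic C–CH2 bonds together (each benzylic C–H traced back to C–B); the ring-B carbon–oxygen bond of the diaryl ether; the ring-A carbon–acetyl bond.
- Enabling feature: both stereocentres are benzylic CH(CH3) carbons, one on ring A ortho to the phenol oxygen and one on ring B ortho to the ether oxygen, each bonded through CH2 to the same 4-methylpent-3-enyl chain.
- Forward: C-acetylation of methylhydroquinone, SNAr etherification with the fluoroketone (joins rings A and B; no ring is formed anywhere in the route), O-methylation, twofold ketone reduction, twofold carbamoylation.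
- Both chains are then attached in one twofold lithiation–borylation, followed by twofold protodeboronation and O-demethylation.
- Stereochemistry: the (S,S)-carbinols come from catalyst-controlled oxazaborolidine reduction and are relayed stereospecifically (retention on lithiation and borylation, inversion on 1,2-migration, retention on protodeboronation) to the (S,S) target.

Key step: step 7

Remark: ring A is the hydroquinone-derived ring that ends as the phenol, ring B is the ring derived from the fluoroketone; Bpin is the pinacolboryl group.

**Route**

Step 1
Reactants: 1 methylhydroquinone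
Product: 2 2',5'-dihydroxy-4'-methylacetophenone
Conditions: AcOH, BF3·OEt2, 90 °C; then H2O
Reagents that add atoms: acetic acid, CC(=O)O
Why: Boron trifluoride-promoted Friedel–Crafts (Fries-type) C-acylation of the hydroquinone, in which the acetyl group should enter at the least hindered doubly activated position, ortho to a hydroxyl and para to the methyl group, and the chelated ortho-hydroxy ketone formed resists a second acylation.

Step 2
Reactants: 2 2',5'-dihydroxy-4'-methylacetophenone; 3 2'-fluoro-4'-methylacetophenone
Product: 4 1-[2-(5-acetyl-4-hydroxy-2-methylphenoxy)-4-methylphenyl]ethanone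
Conditions: K2CO3, DMSO, 100 °C, N2
Reagents that add atoms: none
Why: Nucleophilic aromatic substitution (addition–elimination) of the fluoride activated by its ortho acetyl group, in which the 5'-hydroxyl of 2 should react because the 2'-hydroxyl is chelated to its own ketone and its phenoxide is delocalised into the carbonyl, the same preference that governs monoalkylation of 2',5'-dihydroxyacetophenones.

Step 3
Reactants: 4 1-[2-(5-acetyl-4-hydroxy-2-methylphenoxy)-4-methylphenyl]ethanone
Product: 5 1-[2-(5-acetyl-4-methoxy-2-methylphenoxy)-4-methylphenyl]ethanone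
Conditions: MeI, K2CO3, DMF, 50 °C
Reagents that add atoms: iodomethane, CI
Why: Williamson O-methylation of the remaining chelated phenol, with carbonate too weak a base to C-alkylate the two methyl ketones.

Step 4
Reactants: 5 1-[2-(5-acetyl-4-methoxy-2-methylphenoxy)-4-methylphenyl]ethanone
Product: 6 (1S)-1-[2-[5-[(1S)-1-hydroxyethyl]-4-methoxy-2-methylphenoxy]-4-methylphenyl]ethanol
Conditions: (R)-1-methyl-3,3-diphenyltetrahydro-1H,3H-pyrrolo[1,2-c][1,3,2]oxazaborole (0.2 equiv per ketone), BH3·SMe2, THF, −20 °C; then MeOH, aqueous work-up
Reagents that add atoms: none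
Why: Corey–Bakshi–Shibata reduction, in which each ketone binds the catalyst–borane complex with its aryl group turned away from the catalyst so that hydride should be delivered to the Re face of both carbonyls, setting the two (S)-carbinol centres independently under reagent control.

Step 5
Reactants: 6 (1S)-1-[2-[5-[(1S)-1-hydroxyethyl]-4-methoxy-2-methylphenoxy]-4-methylphenyl]ethanol
Product: 7 (S,S)-bis(N,N-diisopropylcarbamate) of diol 6
Conditions: NaH, i-Pr2NCOCl, THF, 0 °C to reflux
Reagents that add atoms: N,N-diisopropylcarbamoyl chloride, CC(C)N(C(C)C)C(=O)Cl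
Why: O-carbamoylation of the two sodium alkoxides by acyl substitution at the carbamoyl chloride, which does not touch the carbinol C–O bonds and so carries the (S,S) configuration over unchanged.

Step 6
Reactants: 8 5-bromo-2-methylpent-2-ene
Product: 10 4,4,5,5-tetramethyl-2-(4-methylpent-3-enyl)-1,3,2-dioxaborolane, via 4-methylpent-3-enylmagnesium bromide 9 (not isolated)
Conditions: Mg, THF, rt to 40 °C; then i-PrOBpin, −78 °C to rt
Reagents that add atoms: 2-isopropoxy-4,4,5,5-tetramethyl-1,3,2-dioxaborolane, CC(C)OB1OC(C)(C)C(C)(C)O1
Why: Grignard formation from the primary homoallylic bromide followed by substitution of isopropoxide at boron, the standard route to primary alkyl pinacol boronic esters, with the remote trisubstituted alkene inert.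

Step 7
Reactants: 7 (S,S)-bis(N,N-diisopropylcarbamate) of diol 6; 10 4,4,5,5-tetramethyl-2-(4-methylpent-3-enyl)-1,3,2-dioxaborolane
Product: 13 (S,S)-bis(tertiary benzylic pinacol boronic ester) carrying both 4-methylpent-3-enyl chains, via dilithiated biscarbamate 11 (not isolated), via bis(boronate) ate complex 12 (not isolated)
Conditions: s-BuLi (2.6 equiv), Et2O, −78 °C, 1 h; 10 (3 equiv), −78 °C, 2 h; MgBr2·OEt2 in MeOH, −78 °C to rt
Reagents that add atoms: none
Why: Each benzylic C–H of 7 is removed by s-BuLi with retention, guided by complexation to the carbamate carbonyl, to give the configurationally stable dilithio species 11, which takes up two molecules of 10 on the lithium-bearing face to give the bis(ate) complex 12. On warming with MgBr2/MeOH the primary 4-methylpent-3-enyl group on each boron shifts to carbon antiperiplanar to the leaving carbamate, so both benzylic C–CH2 bonds form with inversion while boron stays on carbon. The closest known reaction type is the lithiation–borylation (stereospecific 1,2-metallate rearrangement) of enantioenriched secondary benzylic carbamates with primary alkyl pinacol boronic esters, used here at two remote sites of one molecule; no ring is closed. Both new boron-bearing quaternary stereocentres are controlled only by the (S)-carbinol configurations of 7 through the retention–retention–inversion sequence, which should give (S,S)-13. The step needs full stereospecificity and benzylic rather than ring lithiation; these are secured by the fast carbamate-directed α-deprotonation at −78 °C in ether, the clean migration of a primary alkyl group, and the Lewis acid/methanol additive that hastens migration before the crowded ortho-substituted ate complexes can revert, while the trisubstituted alkenes are spectators.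

Step 8
Reactants: 13 (S,S)-bis(tertiary benzylic pinacol boronic ester) carrying both 4-methylpent-3-enyl chains
Product: 14 1-methoxy-5-methyl-2-[(2S)-6-methylhept-5-en-2-yl]-4-[5-methyl-2-[(2S)-6-methylhept-5-en-2-yl]phenoxy]benzene
Conditions: Bu4NF·3H2O, toluene, 60 °C
Reagents that add atoms: none
Why: Fluoride-promoted protodeboronation of tertiary benzylic pinacol boronic esters, in which fluoride coordination gives a boronate whose benzylic carbon is protonated by water on the face that carried boron, so both C–B bonds should become C–H bonds with retention while the diaryl ether, anisole and alkenes stay intact.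

Step 9
Reactants: 14 1-methoxy-5-methyl-2-[(2S)-6-methylhept-5-en-2-yl]-4-[5-methyl-2-[(2S)-6-methylhept-5-en-2-yl]phenoxy]benzene
Product: 15 5-methyl-2-[(2S)-6-methylhept-5-en-2-yl]-4-[5-methyl-2-[(2S)-6-methylhept-5-en-2-yl]phenoxy]phenol
Conditions: NaSEt, DMF, 130 °C
Reagents that add atoms: none
Why: SN2 demethylation of the aryl methyl ether by ethanethiolate in a dipolar aprotic solvent, chosen because it is non-acidic and should leave the acid-sensitive trisubstituted alkenes, the unactivated diaryl ether and the non-acidic benzylic stereocentres untouched.

**Compound list**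

1 | methylhydroquinone (2-methylbenzene-1,4-diol) | Cc1cc(O)ccc1O | starting material
2 | 2',5'-dihydroxy-4'-methylacetophenone | CC(=O)c1cc(O)c(C)cc1O | intermediate
3 | 2'-fluoro-4'-methylacetophenone | CC(=O)c1ccc(C)cc1F | starting material
4 | 1-[2-(5-acetyl-4-hydroxy-2-methylphenoxy)-4-methylphenyl]ethanone | CC(=O)c1cc(Oc2cc(C)ccc2C(C)=O)c(C)cc1O | intermediate
5 | 1-[2-(5-acetyl-4-methoxy-2-methylphenoxy)-4-methylphenyl]ethanone | CC(=O)c1cc(Oc2cc(C)ccc2C(C)=O)c(C)cc1OC | intermediate
6 | (1S)-1-[2-[5-[(1S)-1-hydroxyethyl]-4-methoxy-2-methylphenoxy]-4-methylphenyl]ethanol | C[C@H](O)c1cc(Oc2cc(C)ccc2[C@H](C)O)c(C)cc1OC | intermediate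
7 | (S,S)-bis(N,N-diisopropylcarbamate) of diol 6 | C[C@H](OC(=O)N(C(C)C)C(C)C)c1cc(Oc2cc(C)ccc2[C@H](C)OC(=O)N(C(C)C)C(C)C)c(C)cc1OC | intermediate
8 | 5-bromo-2-methylpent-2-ene | CC(C)=CCCBr | starting material
9 | 4-methylpent-3-enylmagnesium bromide (formed in the flask) | CC(C)=CCC[Mg]Br | intermediate
10 | 4,4,5,5-tetramethyl-2-(4-methylpent-3-enyl)-1,3,2-dioxaborolane | CC(C)=CCCB1OC(C)(C)C(C)(C)O1 | intermediate
11 | (S,S)-dilithiated biscarbamate, lithium in place of each benzylic hydrogen of 7 (formed in the flask) | C[C@]([Li])(OC(=O)N(C(C)C)C(C)C)c1cc(Oc2cc(C)ccc2[C@]([Li])(C)OC(=O)N(C(C)C)C(C)C)c(C)cc1OC | intermediate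
12 | dilithium bis(boronate) ate complex, each benzylic carbon bonded to a pinacolato(4-methylpent-3-enyl)borate unit with the carbamates still in place (formed in the flask) | C[C@]([B-]1(CCC=C(C)C)OC(C)(C)C(C)(C)O1)(OC(=O)N(C(C)C)C(C)C)c1cc(Oc2cc(C)ccc2[C@]([B-]2(CCC=C(C)C)OC(C)(C)C(C)(C)O2)(C)OC(=O)N(C(C)C)C(C)C)c(C)cc1OC.[Li+].[Li+] | intermediate
13 | 1-methoxy-5-methyl-2-[(2S)-6-methyl-2-(pinacolboryl)hept-5-en-2-yl]-4-[5-methyl-2-[(2S)-6-methyl-2-(pinacolboryl)hept-5-en-2-yl]phenoxy]benzene | CC(C)=CCC[C@](B1OC(C)(C)C(C)(C)O1)(C)c1cc(Oc2cc(C)ccc2[C@@](B2OC(C)(C)C(C)(C)O2)(C)CCC=C(C)C)c(C)cc1OC | intermediate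
14 | 1-methoxy-5-methyl-2-[(2S)-6-methylhept-5-en-2-yl]-4-[5-methyl-2-[(2S)-6-methylhept-5-en-2-yl]phenoxy]benzene | CC(C)=CCC[C@H](C)c1cc(Oc2cc(C)ccc2[C@@H](C)CCC=C(C)C)c(C)cc1OC | intermediate
15 | 5-methyl-2-[(2S)-6-methylhept-5-en-2-yl]-4-[5-methyl-2-[(2S)-6-methylhept-5-en-2-yl]phenoxy]phenol | CC(C)=CCC[C@H](C)c1cc(Oc2cc(C)ccc2[C@@H](C)CCC=C(C)C)c(C)cc1O | target

**Step count**

Total steps: 9. Longest linear sequence: 8 (steps 1 to 5 and 7 to 9); step 6 is a one-step side branch.

**Steps most likely to fail**

Step 7. The second α-deprotonation may lag behind the first, or the crowded ate complexes at the two ortho-substituted benzylic carbons may revert to the lithiated carbamate before migration. Either would leave mono-coupled material or erode stereochemical integrity. The fallback changes the boron electrophile to a less hindered diol ester, whose ate complexes form faster and migrate before they revert. It sets out from 9 and 7. Grignard reagent 9 is quenched with B(OMe)3 and hydrolysed to 4-methylpent-3-enylboronic acid F1. F1 is condensed with 2,2-dimethylpropane-1,3-diol (MgSO4, CH2Cl2) to give 5,5-dimethyl-2-(4-methylpent-3-enyl)-1,3,2-dioxaborinane F2. Lithiation of 7 as in step 7 and capture with F2 should give the (S,S)-bis(neopentyl glycol boronic ester) F3. Protodeboronation of F3 with Bu4NF·3H2O as in step 8 returns to the route at 14.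

Step 2. The chelated 2'-hydroxyl may compete for the fluoroarene, a second arylation may follow, or the doubly deprotonated hydroquinone may be oxidised under the hot basic conditions. The fallback etherifies a phenol with a single hydroxyl and introduces the ring-A acetyl group afterwards. It sets out from 3. SNAr of 3 with commercial 4-methoxy-2-methylphenol (COc1ccc(O)c(C)c1; K2CO3, DMSO, 110 °C) should give 1-[2-(4-methoxy-2-methylphenoxy)-4-methylphenyl]ethanone F4. Friedel–Crafts acetylation of F4 (AcCl, AlCl3, CH2Cl2, 0 °C) is expected to go ortho to the methoxy group and para to the ring-A methyl group, on the ring not deactivated by a ketone. This returns to the route at 5 and bypasses 2 and 4.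

Step 4. Facial selectivity may be insufficient at one of the two ortho-alkoxy ketones, because the neighbouring ether oxygens can compete for borane. This would give diastereomeric diols that are hard to separate and would be carried through the stereospecific sequence. The fallback replaces stoichiometric borane delivery by catalytic pressure hydrogenation with trans-RuCl2[(R)-XylBINAP][(R)-DAIPEN] and KOt-Bu in i-PrOH under H2. That reduction works by outer-sphere hydride and proton transfer without Lewis acid binding to the ether oxygens, tolerates ortho-substituted aryl methyl ketones, and with this catalyst enantiomer is expected to give the (S)-carbinols. It sets out from 5 and returns to the route at 6, and no new compound arises (F0).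

**Further compounds**

F1 | step 7 | 4-methylpent-3-enylboronic acid | CC(C)=CCCB(O)O
F2 | step 7 | 5,5-dimethyl-2-(4-methylpent-3-enyl)-1,3,2-dioxaborinane | CC(C)=CCCB1OCC(C)(C)CO1
F3 | step 7 | (S,S)-bis(neopentyl glycol boronic ester) analogue of 13 | CC(C)=CCC[C@](B1OCC(C)(C)CO1)(C)c1cc(Oc2cc(C)ccc2[C@@](B2OCC(C)(C)CO2)(C)CCC=C(C)C)c(C)cc1OC
F4 | step 2 | 1-[2-(4-methoxy-2-methylphenoxy)-4-methylphenyl]ethanone | CC(=O)c1ccc(C)cc1Oc1ccc(OC)cc1C
F0 | step 4 | none | none
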